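The data are calculated on assumed constants, and the scatter is random.

I began with a leftover. At 15.0 h the north run still held 76.9% of its electrophile, and the south-west run held 27.3%. I wanted the same leftover for three new flasks.

common to all: electrophile 0.20 M
- north: nucleophile 0.39 M; protic impurity 0.10 M; run made earlier
- south-west: nucleophile 1.8 M; protic impurity 0.10 M; run made earlier
- spring: nucleophile 0.500 M; protic impurity 0.100 M; time 30 h
- dusk: nucleophile 1.00 M; protic impurity 0.100 M; time 30 h
- summer: nucleophile 2.00 M; protic impurity 0.100 M; time 30 h

| run | time / h | electrophile / % | product / % |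
|---|---|---|---|
| north | 0.833 | 97.3 | 1.6 |
| north | 2.50 | 93.7 | 5.0 |
| north | 4.00 | 91.4 | 6.9 |
| north | 6.00 | 86.7 | 12.4 |
| north | 10.0 | 82.8 | 16.8 |
| north | 12.0 | 82.0 | 18.5 |
| north | 15.0 | 76.9 | 20.8 |
| south-west | 0.833 | 91.9 | 9.5 |
| south-west | 2.50 | 76.9 | 22.6 |
| south-west | 4.00 | 67.9 | 31.3 |
| south-west | 6.00 | 55.9 | 43.7 |
| south-west | 10.0 | 38.3 | 60.1 |
| south-west | 12.0 | 33.4 | 66.4 |
| south-west | 15.0 | 27.3 | 72.5 |

(each reading ± 1 percentage point)

- the earlier runs were read with a standard deviation of 1 percentage point
- a reading or a percentage of product counts all its forms, free or not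

1. part of the electrophile that has reacted at the end, spring
2. part of the electrophile that has reacted at the end, dusk
3. part of the electrophile that has reacted at the end, summer
4. what raising the concentration of nucleophile from its lowest to its highest value here does to the part of the electrophile that has reacted (changes below 5 percentage points count as none) (no change / it rises / it falls)

I turned each leftover into a loss number L, the natural logarithm of one over the fraction left. A flask that loses the same fraction each hour adds to L evenly (the pseudo-first-order picture). L came to 0.263 in the north run and 1.30 in the south-west run. That is a ratio of 4.94, against 4.62 in nucleophile charge, so I divided L by charge and time. The north run gave 0.0449 L mol⁻¹ h⁻¹, and that figure put spring at 49.0% reacted.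

I doubted this at once, since the north run had not kept an even pace. Up to 6.00 h its figure was 0.0610 L mol⁻¹ h⁻¹. So I took the late pace, the gain in L per hour and per unit of nucleophile charge between the readings at 6.00 h and 15.0 h. In the north run it was 0.0342 L mol⁻¹ h⁻¹, lower than the early figure. In the south-west run it was 0.0442 L mol⁻¹ h⁻¹.

I kept L per charge as read at 15.0 h and added the late pace for the remaining hours. Spring, on north figures, came to 44.7%. Summer, on south-west figures, came to 93.7%. Dusk, on the mean of both, came to 72.3%. One objection stayed: the pace might fall again after the last reading. I therefore read these figures as high rather than low.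

The forecast gave 42% for spring, 67% for dusk and 91% for summer, and its answer on the trend was it rises, with the remark “Conversion clearly rises with nucleophile”. The flasks gave 42.2% for spring, 69.8% for dusk and 93.4% for summer, and the answer on the trend was it rises, by 51 percentage points.

    nucleophile + acid set free ⇌ protonated nucleophile, settled at all times (K = 36.0 L mol⁻¹)
    nucleophile + product ⇌ idle adduct, settled at all times (K = 21.9 L mol⁻¹)
    electrophile + nucleophile ⇌ acid set free + product (K = 0.680, k = 0.0602 L mol⁻¹ h⁻¹)
    nucleophile + protic impurity → quenched reagent (k = 0.152 L mol⁻¹ h⁻¹)

Spring's own late pace, from 15.0 h to 30.0 h, was 0.0283 L mol⁻¹ h⁻¹, lower than the north run's 0.0342 L mol⁻¹ h⁻¹. On north figures, the neighbour of dusk charged with 0.40 M of nucleophile came to 37.8%, and it stood at 35.0%. Left ten times as long, summer went from 93.4% to >99.9%, and dusk went from 69.8% to 99.2%. Spring went from 42.2% to 72.3%, at an average late pace of 0.00544 L mol⁻¹ h⁻¹.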